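**Plan**

- Retrosynthesis first cuts the four benzyl ethers and the four ester C–O bonds. This leads back to a tetra-oxygenated p-terphenyl in which the oxygen pair O1/O2 carries a free hydroxyl and a tert-butyl ether, and the pair O4/O5 is tied up as a silylene.
- That arene is the reduced form of a 3,6-diaryl-1,4-benzoquinone with carbonyls at C1 and C4. Its ring is cut at C4–C5 and C6–C1 into a four-carbon unit C1–C2–C3–C4 (aryl tert-butoxy cyclobutenedione) and a two-carbon unit C5–C6 (aryl siloxyalkyne).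
- Forward: an aryllithium and di-tert-butyl squarate give the cyclobutenedione; acetylide oxidation and O-silylation give the siloxyalkyne; cobalt joins them and closes the central ring, the only ring made.
- The chain is then finished by desilylation, reduction, silylene bridging of O4/O5, acetylation and tert-butyl-to-3-phenylpropanoyl exchange at O1/O2, unbridging, double esterification at O4/O5 and hydrogenolysis.
- Both (R)-carbinol centres are bought as methyl (R)-3-hydroxybutanoate and carried through as the O-benzyl acid; no stereocentre is formed or touched elsewhere.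

Key step: step 3

Remark: central-ring locants are C1 (acetoxy), C2 (3-phenylpropanoyloxy), C3 (aryl), C4 and C5 (hydroxybutanoyloxy), C6 (aryl). Because C3/C6 carry the same aryl group and C4/C5 the same oxygen substituents, exchanging the two acyl groups between O1 and O2 gives the identical compound, so acyl migration between these two oxygens is of no consequence.

**Route**

Step 1
Reactants: 1 1-(benzyloxy)-4-bromobenzene; 2 di-tert-butyl squarate (3,4-di-tert-butoxycyclobut-3-ene-1,2-dione)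
Product: 5 3-[4-(benzyloxy)phenyl]-4-tert-butoxycyclobut-3-ene-1,2-dione, via 4-(benzyloxy)phenyllithium 3 (not isolated), via lithium alkoxide adduct 4 (not isolated)
Conditions: n-BuLi, THF, −78 °C; added to 2, THF, −78 °C; (CF3CO)2O, −78 → 0 °C; aq. NaHCO3
Reagents that add atoms: none
Why: Bromine–lithium exchange gives the aryllithium, which adds once to a squarate carbonyl, and trifluoroacetylation of the tertiary alkoxide triggers the known squarate-to-cyclobutenedione rearrangement (ionisation assisted by the vinylogous tert-butoxy group, then loss of the tert-butyl cation from the oxocarbenium ion).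

Step 2
Reactants: 6 1-(benzyloxy)-4-ethynylbenzene
Product: 9 1-(benzyloxy)-4-{[(triisopropylsilyl)oxy]ethynyl}benzene, via lithium acetylide 7 (not isolated), via lithium ynolate 8 (not isolated)
Conditions: n-BuLi, THF, −78 °C; t-BuOOLi (from t-BuOOH, LiN(SiMe3)2), −78 → 0 °C; i-Pr3SiOTf, −78 → 0 °C
Reagents that add atoms: tert-butyl hydroperoxide CC(C)(C)OO; triisopropylsilyl trifluoromethanesulfonate CC(C)[Si](OS(=O)(=O)C(F)(F)F)(C(C)C)C(C)C
Why: Oxidation of a lithium acetylide by lithium tert-butyl peroxide (Julia ynolate synthesis) gives the ynolate, which the bulky silyl triflate should silylate on oxygen rather than carbon.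

Step 3
Reactants: 5 3-[4-(benzyloxy)phenyl]-4-tert-butoxycyclobut-3-ene-1,2-dione; 9 1-(benzyloxy)-4-{[(triisopropylsilyl)oxy]ethynyl}benzene
Product: 11 3,6-bis[4-(benzyloxy)phenyl]-2-tert-butoxy-5-[(triisopropylsilyl)oxy]-1,4-benzoquinone, via maleoylcobalt complex 10 (not isolated)
Conditions: ClCo(PPh3)3, C6H6, rt; then 9, AgBF4, 2,6-di-tert-butyl-4-methylpyridine, MeCN, rt → 50 °C; air on work-up
Reagents that add atoms: none
Why: Proposed new method: monovalent cobalt should add oxidatively into the bond between the two carbonyl carbons of 5 (the future C1 and C4) to give the five-membered trivalent maleoylcobalt chloride 10; AgBF4 removes chloride, the siloxyalkyne binds and inserts into the C1 acyl–cobalt bond so that its aryl-bearing carbon (C6) joins C1, and C–C reductive elimination from the seven-membered cobaltacycle joins the oxygen-bearing carbon (C5) to C4. The closest known reaction type is the benzoquinone and naphthoquinone synthesis from cyclobutenedione-derived maleoyl- and phthaloylcobalt complexes with alkyl-, aryl- or terminal alkynes, which has not been run with an ynol silyl ether. The six-membered carbocycle closes as a formal [4+2] union of the C1–C4 diacyl unit with the two alkyne carbons, the last bond forming by reductive elimination at cobalt and not in a pericyclic step. No stereocentre is formed. The step needs head-to-tail orientation (2,5-dioxygenated, 3,6-diaryl) rather than head-to-head; the ynol ether is polarised so that its aryl-bearing carbon is the nucleophilic end, and of the two acyl carbons C1 lies outside the tert-butoxy vinylogous ester and is the more electrophilic, in line with the ability of alkoxy-substituted maleoyl complexes to tell their two acyl carbons apart with unsymmetrical alkynes. The hindered pyridine keeps the medium free of acid, which would otherwise hydrolyse or oligomerise the siloxyalkyne and strip the tert-butyl group.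

Step 4
Reactants: 11 3,6-bis[4-(benzyloxy)phenyl]-2-tert-butoxy-5-[(triisopropylsilyl)oxy]-1,4-benzoquinone
Product: 12 3,6-bis[4-(benzyloxy)phenyl]-2-tert-butoxy-5-hydroxy-1,4-benzoquinone
Conditions: Bu4NF, AcOH, THF, 0 °C
Reagents that add atoms: none
Why: Fluoride cleavage of the silyl vinylogous ester (desilylation) under acetic acid buffering should leave the tert-butyl vinylogous ester and the benzyl ethers intact.

Step 5
Reactants: 12 3,6-bis[4-(benzyloxy)phenyl]-2-tert-butoxy-5-hydroxy-1,4-benzoquinone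
Product: 13 3,6-bis[4-(benzyloxy)phenyl]-5-tert-butoxybenzene-1,2,4-triol
Conditions: Na2S2O4, THF/H2O, rt, argon; used at once
Reagents that add atoms: none
Why: Dithionite reduction of a quinone to its hydroquinone is a standard two-electron reduction that spares benzyl and tert-butyl ethers.

Step 6
Reactants: 13 3,6-bis[4-(benzyloxy)phenyl]-5-tert-butoxybenzene-1,2,4-triol
Product: 14 4,7-bis[4-(benzyloxy)phenyl]-6-tert-butoxy-2,2-di-tert-butyl-1,3,2-benzodioxasilol-5-ol
Conditions: t-Bu2Si(OTf)2 (1 equiv), 2,6-lutidine, CH2Cl2, −20 → 0 °C, argon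
Reagents that add atoms: di-tert-butylsilyl bis(trifluoromethanesulfonate) CC(C)(C)[Si](OS(=O)(=O)C(F)(F)F)(OS(=O)(=O)C(F)(F)F)C(C)(C)C
Why: Cyclic silylene formation on a catechol should pick out O4/O5, the only vicinal pair, while the lone C1 hydroxyl, flanked by tert-butoxy and aryl, is the most hindered and cannot close a ring.

Step 7
Reactants: 14 4,7-bis[4-(benzyloxy)phenyl]-6-tert-butoxy-2,2-di-tert-butyl-1,3,2-benzodioxasilol-5-ol
Product: 15 4,7-bis[4-(benzyloxy)phenyl]-6-tert-butoxy-2,2-di-tert-butyl-1,3,2-benzodioxasilol-5-yl acetate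
Conditions: Ac2O, pyridine, DMAP (cat.), CH2Cl2, rt
Reagents that add atoms: acetic anhydride CC(=O)OC(C)=O
Why: DMAP-catalysed acetylation (nucleophilic catalysis) should esterify the one remaining phenol.

Step 8
Reactants: 15 4,7-bis[4-(benzyloxy)phenyl]-6-tert-butoxy-2,2-di-tert-butyl-1,3,2-benzodioxasilol-5-yl acetate
Product: 16 4,7-bis[4-(benzyloxy)phenyl]-2,2-di-tert-butyl-6-hydroxy-1,3,2-benzodioxasilol-5-yl acetate
Conditions: CF3CO2H, CH2Cl2 (1:5), 0 °C
Reagents that add atoms: none
Why: Acidolysis of an aryl tert-butyl ether (loss of the tert-butyl cation as isobutene) is faster than cleavage of aryl benzyl ethers, the aryl acetate or the hindered aryl silylene.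

Step 9
Reactants: 16 4,7-bis[4-(benzyloxy)phenyl]-2,2-di-tert-butyl-6-hydroxy-1,3,2-benzodioxasilol-5-yl acetate
Product: 17 6-acetoxy-4,7-bis[4-(benzyloxy)phenyl]-2,2-di-tert-butyl-1,3,2-benzodioxasilol-5-yl 3-phenylpropanoate
Conditions: PhCH2CH2COCl, Et3N, DMAP (cat.), CH2Cl2, 0 °C
Reagents that add atoms: 3-phenylpropanoyl chloride O=C(Cl)CCc1ccccc1
Why: Acylation of the phenol by an acid chloride under DMAP catalysis should be clean, and any acetyl shift between O1 and O2 is degenerate.

Step 10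
Reactants: 17 6-acetoxy-4,7-bis[4-(benzyloxy)phenyl]-2,2-di-tert-butyl-1,3,2-benzodioxasilol-5-yl 3-phenylpropanoate
Product: 18 2-acetoxy-3,6-bis[4-(benzyloxy)phenyl]-4,5-dihydroxyphenyl 3-phenylpropanoate
Conditions: HF·pyridine, pyridine, THF, 0 °C
Reagents that add atoms: none
Why: Fluoride cleavage of the two Si–O bonds under buffered, non-basic conditions should spare the aryl esters, which cannot migrate because neither freed hydroxyl is ortho to an ester.

Step 11
Reactants: 19 methyl (R)-3-hydroxybutanoate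
Product: 20 methyl (R)-3-(benzyloxy)butanoate
Conditions: BnOC(=NH)CCl3, TfOH (cat.), CH2Cl2/cyclohexane, rt
Reagents that add atoms: benzyl 2,2,2-trichloroacetimidate ClC(Cl)(Cl)C(=N)OCc1ccccc1
Why: Acid-catalysed O-benzylation with the trichloroacetimidate avoids base and hence β-elimination to the crotonate, and it does not involve the stereocentre.

Step 12
Reactants: 20 methyl (R)-3-(benzyloxy)butanoate
Product: 21 (R)-3-(benzyloxy)butanoic acid
Conditions: LiOH, THF/H2O, 0 °C → rt; then aq. HCl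
Reagents that add atoms: lithium hydroxide [Li+].[OH-]
Why: Saponification of the methyl ester under mild conditions should not cause β-elimination and leaves the (R)-centre untouched.

Step 13
Reactants: 18 2-acetoxy-3,6-bis[4-(benzyloxy)phenyl]-4,5-dihydroxyphenyl 3-phenylpropanoate; 21 (R)-3-(benzyloxy)butanoic acid
Product: 22 2-acetoxy-3,6-bis[4-(benzyloxy)phenyl]-4,5-bis{[(R)-3-(benzyloxy)butanoyl]oxy}phenyl 3-phenylpropanoate
Conditions: 21 (2.5 equiv), DCC, DMAP (cat.), CH2Cl2, 0 °C → rt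
Reagents that add atoms: none
Why: Steglich esterification should acylate both phenolic hydroxyls, and the two (R)-centres come unchanged from the chiral-pool acid.

Step 14
Reactants: 22 2-acetoxy-3,6-bis[4-(benzyloxy)phenyl]-4,5-bis{[(R)-3-(benzyloxy)butanoyl]oxy}phenyl 3-phenylpropanoate
Product: 23 curtisian V
Conditions: H2 (1 atm), Pd/C, EtOAc, rt
Reagents that add atoms: none
Why: Hydrogenolysis over palladium on carbon should remove the two aryl and two alkyl benzyl ethers in a non-nucleophilic solvent, leaving the four aryl esters and the (R)-carbinol centres untouched.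

**Compound list**

1 | 1-(benzyloxy)-4-bromobenzene | Brc1ccc(OCc2ccccc2)cc1 | starting material
2 | di-tert-butyl squarate (3,4-di-tert-butoxycyclobut-3-ene-1,2-dione) | CC(C)(C)OC1=C(OC(C)(C)C)C(=O)C1=O | starting material
3 | 4-(benzyloxy)phenyllithium (not isolated) | [Li]c1ccc(OCc2ccccc2)cc1 | intermediate
4 | lithium 1-[4-(benzyloxy)phenyl]-2,3-di-tert-butoxy-4-oxocyclobut-2-en-1-olate, racemic (not isolated) | [Li]OC1(c2ccc(OCc3ccccc3)cc2)C(OC(C)(C)C)=C(OC(C)(C)C)C1=O | intermediate
5 | 3-[4-(benzyloxy)phenyl]-4-tert-butoxycyclobut-3-ene-1,2-dione | O=C1C(=O)C(OC(C)(C)C)=C1c1ccc(OCc2ccccc2)cc1 | intermediate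
6 | 1-(benzyloxy)-4-ethynylbenzene | C#Cc1ccc(OCc2ccccc2)cc1 | starting material
7 | lithium [4-(benzyloxy)phenyl]acetylide (not isolated) | [Li]C#Cc1ccc(OCc2ccccc2)cc1 | intermediate
8 | lithium 2-[4-(benzyloxy)phenyl]ethynolate (not isolated) | [Li]OC#Cc1ccc(OCc2ccccc2)cc1 | intermediate
9 | 1-(benzyloxy)-4-{[(triisopropylsilyl)oxy]ethynyl}benzene | CC(C)[Si](OC#Cc1ccc(OCc2ccccc2)cc1)(C(C)C)C(C)C | intermediate
10 | chlorobis(triphenylphosphine) maleoylcobalt complex: five-membered cobaltacycle in which trivalent cobalt bridges the two acyl carbons of the 2-[4-(benzyloxy)phenyl]-3-tert-butoxybut-2-enedioyl unit (not isolated) | O=C1C(c2ccc(OCc3ccccc3)cc2)=C(OC(C)(C)C)C(=O)[Co-2]1(Cl)([P+](c1ccccc1)(c1ccccc1)c1ccccc1)[P+](c1ccccc1)(c1ccccc1)c1ccccc1 | intermediate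
11 | 3,6-bis[4-(benzyloxy)phenyl]-2-tert-butoxy-5-[(triisopropylsilyl)oxy]-1,4-benzoquinone | O=C1C(OC(C)(C)C)=C(c2ccc(OCc3ccccc3)cc2)C(=O)C(O[Si](C(C)C)(C(C)C)C(C)C)=C1c1ccc(OCc2ccccc2)cc1 | intermediate
12 | 3,6-bis[4-(benzyloxy)phenyl]-2-tert-butoxy-5-hydroxy-1,4-benzoquinone | O=C1C(OC(C)(C)C)=C(c2ccc(OCc3ccccc3)cc2)C(=O)C(O)=C1c1ccc(OCc2ccccc2)cc1 | intermediate
13 | 3,6-bis[4-(benzyloxy)phenyl]-5-tert-butoxybenzene-1,2,4-triol | Oc1c(OC(C)(C)C)c(-c2ccc(OCc3ccccc3)cc2)c(O)c(O)c1-c1ccc(OCc2ccccc2)cc1 | intermediate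
14 | 4,7-bis[4-(benzyloxy)phenyl]-6-tert-butoxy-2,2-di-tert-butyl-1,3,2-benzodioxasilol-5-ol | Oc1c(OC(C)(C)C)c(-c2ccc(OCc3ccccc3)cc2)c2O[Si](C(C)(C)C)(C(C)(C)C)Oc2c1-c1ccc(OCc2ccccc2)cc1 | intermediate
15 | 4,7-bis[4-(benzyloxy)phenyl]-6-tert-butoxy-2,2-di-tert-butyl-1,3,2-benzodioxasilol-5-yl acetate | CC(=O)Oc1c(OC(C)(C)C)c(-c2ccc(OCc3ccccc3)cc2)c2O[Si](C(C)(C)C)(C(C)(C)C)Oc2c1-c1ccc(OCc2ccccc2)cc1 | intermediate
16 | 4,7-bis[4-(benzyloxy)phenyl]-2,2-di-tert-butyl-6-hydroxy-1,3,2-benzodioxasilol-5-yl acetate | CC(=O)Oc1c(O)c(-c2ccc(OCc3ccccc3)cc2)c2O[Si](C(C)(C)C)(C(C)(C)C)Oc2c1-c1ccc(OCc2ccccc2)cc1 | intermediate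
17 | 6-acetoxy-4,7-bis[4-(benzyloxy)phenyl]-2,2-di-tert-butyl-1,3,2-benzodioxasilol-5-yl 3-phenylpropanoate | CC(=O)Oc1c(OC(=O)CCc2ccccc2)c(-c2ccc(OCc3ccccc3)cc2)c2O[Si](C(C)(C)C)(C(C)(C)C)Oc2c1-c1ccc(OCc2ccccc2)cc1 | intermediate
18 | 2-acetoxy-3,6-bis[4-(benzyloxy)phenyl]-4,5-dihydroxyphenyl 3-phenylpropanoate | CC(=O)Oc1c(OC(=O)CCc2ccccc2)c(-c2ccc(OCc3ccccc3)cc2)c(O)c(O)c1-c1ccc(OCc2ccccc2)cc1 | intermediate
19 | methyl (R)-3-hydroxybutanoate | COC(=O)C[C@@H](C)O | starting material
20 | methyl (R)-3-(benzyloxy)butanoate | COC(=O)C[C@@H](C)OCc1ccccc1 | intermediate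
21 | (R)-3-(benzyloxy)butanoic acid | OC(=O)C[C@@H](C)OCc1ccccc1 | intermediate
22 | 2-acetoxy-3,6-bis[4-(benzyloxy)phenyl]-4,5-bis{[(R)-3-(benzyloxy)butanoyl]oxy}phenyl 3-phenylpropanoate | CC(=O)Oc1c(OC(=O)CCc2ccccc2)c(-c2ccc(OCc3ccccc3)cc2)c(OC(=O)C[C@@H](C)OCc2ccccc2)c(OC(=O)C[C@@H](C)OCc2ccccc2)c1-c1ccc(OCc2ccccc2)cc1 | intermediate
23 | curtisian V, 2-acetoxy-4,5-bis{[(R)-3-hydroxybutanoyl]oxy}-3,6-bis(4-hydroxyphenyl)phenyl 3-phenylpropanoate | CC(=O)Oc1c(OC(=O)CCc2ccccc2)c(-c2ccc(O)cc2)c(OC(=O)C[C@@H](C)O)c(OC(=O)C[C@@H](C)O)c1-c1ccc(O)cc1 | target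

**Step count and risks**

Total step count: 14. Longest linear sequence: 11 steps (steps 1, 3, 4, 5, 6, 7, 8, 9, 10, 13, 14).

Steps most likely to fail:

Step 3. The alkyne may insert in the reversed orientation and so give the 2,6-dioxygenated 3,5-diaryl quinone, or the siloxyalkyne may be lost to acid- or silver-induced hydrolysis and oligomerisation before cobalt takes it up. The fallback uses known chemistry, sets out from 1 and returns to the route at 16.
- Bromide 1 is lithiated and borylated (n-BuLi, B(Oi-Pr)3, then aq. HCl) to 4-(benzyloxy)phenylboronic acid F1.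
- Commercial bromanil is converted by NaOMe in methanol into 2,5-dibromo-3,6-dimethoxy-1,4-benzoquinone F2.
- A twofold Suzuki–Miyaura coupling of F2 with F1 (Pd(PPh3)4, K3PO4, dioxane, 90 °C) should give 3,6-bis[4-(benzyloxy)phenyl]-2,5-dimethoxy-1,4-benzoquinone F3.
- Hydrolysis of both vinylogous methyl esters (aq. NaOH, THF/MeOH, then HCl) gives 3,6-bis[4-(benzyloxy)phenyl]-2,5-dihydroxy-1,4-benzoquinone F4, and Na2S2O4 reduces it to 3,6-bis[4-(benzyloxy)phenyl]benzene-1,2,4,5-tetrol F5.
- One equivalent of t-Bu2Si(OTf)2 with 2,6-lutidine bridges one of the two equivalent catechol units to give 4,7-bis[4-(benzyloxy)phenyl]-2,2-di-tert-butyl-1,3,2-benzodioxasilole-5,6-diol F6.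
- Mono-acetylation of F6 (Ac2O, 1 equiv, pyridine) gives 16; over-reacted and unreacted material is separated and recycled.
- The cost is that the two oxygen pairs are then told apart statistically on symmetric intermediates and not by the ring-forming step.

Step 6. The electron-rich triol may re-oxidise to the hydroxyquinone under the basic silylation conditions, and silylation of the isolated C1 hydroxyl may compete with ring closure. The fallback sets out from 13 and returns at 15.
- Triol 13 is heated with PhB(OH)2 in toluene with azeotropic removal of water and without base. Boronic esters form reversibly and only the vicinal O4/O5 pair can close a ring, so the product should be 4,7-bis[4-(benzyloxy)phenyl]-6-tert-butoxy-2-phenyl-1,3,2-benzodioxaborol-5-ol F7.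
- Acetylation in the same flask (Ac2O, pyridine) gives 4,7-bis[4-(benzyloxy)phenyl]-6-tert-butoxy-2-phenyl-1,3,2-benzodioxaborol-5-yl acetate F8.
- Exchange of boron onto pinacol releases 3,6-bis[4-(benzyloxy)phenyl]-2-tert-butoxy-4,5-dihydroxyphenyl acetate F9, which has no third hydroxyl and is much less prone to oxidation.
- Treatment of F9 with t-Bu2Si(OTf)2 and 2,6-lutidine then gives 15.

Step 13. The esterification may stall after the first acylation of the hindered catechol, and the activated benzyloxy acid may undergo base-induced β-elimination to crotonyl esters. The fallback sets out from 18 and returns at 23.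
- Diol 18 is heated with 2,2,6-trimethyl-4H-1,3-dioxin-4-one in toluene at 110 °C. The acetylketene released acylates hindered phenols without base and should give 2-acetoxy-3,6-bis[4-(benzyloxy)phenyl]-4,5-bis(3-oxobutanoyloxy)phenyl 3-phenylpropanoate F10.
- Noyori hydrogenation of both β-keto esters (H2, RuCl2[(R)-BINAP], CH2Cl2) sets the two (R)-carbinol centres under catalyst control and gives 2-acetoxy-3,6-bis[4-(benzyloxy)phenyl]-4,5-bis{[(R)-3-hydroxybutanoyl]oxy}phenyl 3-phenylpropanoate F11.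
- Hydrogenolysis (H2, Pd/C, EtOAc) then leads to 23.
- The stereocentres then come from the ligand and not from the chiral pool, and steps 11 and 12 are no longer needed.

Further compounds
F1 | step 3 | 4-(benzyloxy)phenylboronic acid | OB(O)c1ccc(OCc2ccccc2)cc1
F2 | step 3 | 2,5-dibromo-3,6-dimethoxy-1,4-benzoquinone | COC1=C(Br)C(=O)C(OC)=C(Br)C1=O
F3 | step 3 | 3,6-bis[4-(benzyloxy)phenyl]-2,5-dimethoxy-1,4-benzoquinone | COC1=C(c2ccc(OCc3ccccc3)cc2)C(=O)C(OC)=C(c2ccc(OCc3ccccc3)cc2)C1=O
F4 | step 3 | 3,6-bis[4-(benzyloxy)phenyl]-2,5-dihydroxy-1,4-benzoquinone | OC1=C(c2ccc(OCc3ccccc3)cc2)C(=O)C(O)=C(c2ccc(OCc3ccccc3)cc2)C1=O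
F5 | step 3 | 3,6-bis[4-(benzyloxy)phenyl]benzene-1,2,4,5-tetrol | Oc1c(O)c(-c2ccc(OCc3ccccc3)cc2)c(O)c(O)c1-c1ccc(OCc2ccccc2)cc1
F6 | step 3 | 4,7-bis[4-(benzyloxy)phenyl]-2,2-di-tert-butyl-1,3,2-benzodioxasilole-5,6-diol | Oc1c(O)c(-c2ccc(OCc3ccccc3)cc2)c2O[Si](C(C)(C)C)(C(C)(C)C)Oc2c1-c1ccc(OCc2ccccc2)cc1
F7 | step 6 | 4,7-bis[4-(benzyloxy)phenyl]-6-tert-butoxy-2-phenyl-1,3,2-benzodioxaborol-5-ol | Oc1c(OC(C)(C)C)c(-c2ccc(OCc3ccccc3)cc2)c2OB(c3ccccc3)Oc2c1-c1ccc(OCc2ccccc2)cc1
F8 | step 6 | 4,7-bis[4-(benzyloxy)phenyl]-6-tert-butoxy-2-phenyl-1,3,2-benzodioxaborol-5-yl acetate | CC(=O)Oc1c(OC(C)(C)C)c(-c2ccc(OCc3ccccc3)cc2)c2OB(c3ccccc3)Oc2c1-c1ccc(OCc2ccccc2)cc1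
F9 | step 6 | 3,6-bis[4-(benzyloxy)phenyl]-2-tert-butoxy-4,5-dihydroxyphenyl acetate | CC(=O)Oc1c(OC(C)(C)C)c(-c2ccc(OCc3ccccc3)cc2)c(O)c(O)c1-c1ccc(OCc2ccccc2)cc1
F10 | step 13 | 2-acetoxy-3,6-bis[4-(benzyloxy)phenyl]-4,5-bis(3-oxobutanoyloxy)phenyl 3-phenylpropanoate | CC(=O)Oc1c(OC(=O)CCc2ccccc2)c(-c2ccc(OCc3ccccc3)cc2)c(OC(=O)CC(C)=O)c(OC(=O)CC(C)=O)c1-c1ccc(OCc2ccccc2)cc1
F11 | step 13 | 2-acetoxy-3,6-bis[4-(benzyloxy)phenyl]-4,5-bis{[(R)-3-hydroxybutanoyl]oxy}phenyl 3-phenylpropanoate | CC(=O)Oc1c(OC(=O)CCc2ccccc2)c(-c2ccc(OCc3ccccc3)cc2)c(OC(=O)C[C@@H](C)O)c(OC(=O)C[C@@H](C)O)c1-c1ccc(OCc2ccccc2)cc1
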